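**Retrosynthetic overview**

1. Locants: enone ring C1 (C=O), C2 (carries Cα of the acid), C3 (carries quaternary C1′ of the trimethylcyclohexane), C4, C5, C6 (carries CH2O). End game: 21 ⇐ hydroxy acid 20 ⇐ enone acid 19 ⇐ E1cB opening of the temporary γ-lactone 18 ⇐ diol 17.
2. Key disconnection C2–C3: the cyclohexenone ring is closed by a ligand-controlled CuH reductive aldol cyclisation of the acyclic enedione 15; hydride delivery to Cα sets the propanoate centre and creates the C2 enolate that attacks the C3 ketone.
3. Enabling feature: C2=C3 of the enone ring is an aldol retron. C3 carries the hydrogen-free C1′, so a C3 ketone can only be the acceptor. C2 carries Cα, so a Cα=C2 enone gives the C2 enolate regiospecifically and leaves C6 untouched.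
4. 15 ⇐ Nozaki–Hiyama–Kishi coupling (C1–C2) of aldehyde 11 with iodide 13; 11 ⇐ enamine-catalysed Michael addition (C5–C6, sets C6) of aldehyde 10 to vinyl ketone 9; 9 ⇐ aldehyde 7 ⇐ Cu-catalysed alkenyl conjugate addition to 1 (sets C1′), then gem-dimethylation.
5. Ring order: the trimethylcyclohexane ring is bought with 1 and completed in step 2; the cyclohexenone ring is closed last (step 10); the lactone of step 11 is a temporary ring, opened again in step 12.

Key step: step 10

Assumption: 10 and 12 are treated as purchasable building blocks (each is otherwise one known step from mono-silylated propane-1,3-diol and from propargyl alcohol, respectively).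
Remark: in the two ligand-controlled steps (1 and 10) the ligand antipode is defined by the product it must give (3S in 4; hydride on the Si face of Cα in 15) and is to be confirmed in the first run; both antipodes are commercial.
Remark: the acetal carbons of 6, the carbinol carbons of 8 and 14, and C2/C3 of 16, 17 and 18 are transient centres written without configuration, because every isomer converges on the same later compound.

**Route**

Step 1
Reactants: 1 3-methylcyclohex-2-en-1-one; 2 hex-1-yne
Product: 4 (3S)-3-[(1E)-hex-1-en-1-yl]-3-methylcyclohexan-1-one, via hexenylalane 3 (not isolated)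
Conditions: 2, DIBAL-H, heptane, 55 °C; then 1, CuTC (10 mol %), chiral phosphinamine ligand of the SimplePhos type (11 mol %), Et2O, −30 °C; aq. HCl
Reagents that add atoms: none
Why: syn-hydroalumination gives the (E)-alkenylalane, and its copper-catalysed asymmetric conjugate addition to a β-methyl cyclohexenone is a well-precedented route to an alkenyl-bearing quaternary centre, the ligand choosing the enone face and so setting C1′.

Step 2
Reactants: 4
Product: 5 (1S)-1-[(1E)-hex-1-en-1-yl]-1,3,3-trimethylcyclohexane
Conditions: Me2Zn, TiCl4, CH2Cl2, −40 °C; then 4, −40 → 0 °C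
Reagents that add atoms: dimethyltitanium dichloride, C[Ti](C)(Cl)Cl (made in the flask from dimethylzinc and titanium tetrachloride)
Why: geminal dimethylation of a ketone with Me2TiCl2 (methyl addition, then replacement of the tertiary Ti–O bond by a second methyl) turns C=O into CMe2 without touching the remote quaternary centre.

Step 3
Reactants: 5
Product: 7 (1S)-1,3,3-trimethylcyclohexane-1-carbaldehyde, via ozonide 6 (not isolated)
Conditions: O3, CH2Cl2, −78 °C; then Me2S, −78 → 23 °C
Reagents that add atoms: ozone, [O-][O+]=O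
Why: ozonolysis with reductive work-up cleaves the disubstituted alkene to a neopentyl aldehyde that has no α-hydrogen, so C1′ cannot epimerise.

Step 4
Reactants: 7
Product: 8 1-[(1S)-1,3,3-trimethylcyclohexyl]prop-2-en-1-ol (both carbinol epimers)
Conditions: CH2=CHMgBr, THF, −78 → 0 °C
Reagents that add atoms: vinylmagnesium bromide, C=C[Mg]Br
Why: Grignard 1,2-addition to the aldehyde; the new carbinol centre is irrelevant because it is oxidised in the next step.

Step 5
Reactants: 8
Product: 9 1-[(1S)-1,3,3-trimethylcyclohexyl]prop-2-en-1-one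
Conditions: Dess–Martin periodinane, CH2Cl2, 0 → 23 °C
Reagents that add atoms: none
Why: Dess–Martin oxidation of the allylic alcohol gives the vinyl ketone under conditions free of strong acid or base, which would polymerise it.

Step 6
Reactants: 9; 10 3-[(tert-butyldiphenylsilyl)oxy]propanal
Product: 11 (2S)-2-{[(tert-butyldiphenylsilyl)oxy]methyl}-5-oxo-5-[(1S)-1,3,3-trimethylcyclohexyl]pentanal
Conditions: (S)-2-[methoxy(diphenyl)methyl]pyrrolidine (10 mol %), ethyl 3,4-dihydroxybenzoate (20 mol %), 10 (2 equiv), CH2Cl2, 4 °C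
Reagents that add atoms: none
Why: enamine-catalysed Michael addition of an aldehyde to a vinyl ketone, in which the (E)-enamine is shielded on one face by the CPh2OMe group so that the enone adds to the open face and C6 (S) is set by the catalyst, independently of the remote C1′.

Step 7
Reactants: 12 (2E)-3-iodo-2-methylprop-2-en-1-ol
Product: 13 triethyl{[(2E)-3-iodo-2-methylprop-2-en-1-yl]oxy}silane
Conditions: TESCl, imidazole, CH2Cl2, 0 °C
Reagents that add atoms: chlorotriethylsilane, CC[Si](Cl)(CC)CC
Why: silyl ether formation masks the allylic alcohol through both oxidations with a group that is later lost in the acidic work-up of the key step.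

Step 8
Reactants: 11; 13
Product: 14 (4S,6E)-4-{[(tert-butyldiphenylsilyl)oxy]methyl}-5-hydroxy-7-methyl-8-[(triethylsilyl)oxy]-1-[(1S)-1,3,3-trimethylcyclohexyl]oct-6-en-1-one (both C5 epimers)
Conditions: CrCl2 (4 equiv), NiCl2 (2 mol %), DMSO, 23 °C
Reagents that add atoms: none
Why: Nozaki–Hiyama–Kishi coupling, in which the alkenylchromium formed with retention of the E geometry adds to the aldehyde and not to the hindered ketone, under non-basic conditions that leave the α-centre C6 intact.

Step 9
Reactants: 14
Product: 15 (4S,6E)-4-{[(tert-butyldiphenylsilyl)oxy]methyl}-7-methyl-8-[(triethylsilyl)oxy]-1-[(1S)-1,3,3-trimethylcyclohexyl]oct-6-ene-1,5-dione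
Conditions: Dess–Martin periodinane, pyridine, CH2Cl2, 0 → 23 °C
Reagents that add atoms: none
Why: buffered Dess–Martin oxidation converts the allylic alcohol into the β,β-disubstituted enone while preserving C6 and the alkene geometry.

Step 10
Reactants: 15
Product: 17 (6S)-6-{[(tert-butyldiphenylsilyl)oxy]methyl}-3-hydroxy-2-[(2R)-1-hydroxypropan-2-yl]-3-[(1S)-1,3,3-trimethylcyclohexyl]cyclohexan-1-one, via silyl aldolate 16 (not isolated)
Conditions: Cu(OAc)2·H2O (5 mol %), Josiphos ligand PPF-P(t-Bu)2 (5 mol %), (EtO)2MeSiH (2 equiv), PhMe, −20 → 0 °C; then AcOH/THF/H2O, 23 °C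
Reagents that add atoms: none
Why: Ligated CuH adds hydride to Cα, the β-carbon of the C1 enone, which sets Cα and gives the copper enolate regiospecifically at C2; this enolate adds to the C3 ketone, and σ-bond metathesis of the copper aldolate with the silane gives silyl ether 16 and returns CuH. The closest known reaction is the CuH-catalysed enantioselective intramolecular reductive aldol cyclisation of β,β-disubstituted enones that carry a ketone in the α′ chain. The ring closes in the 6-(enolendo)-exo-trig mode through a chair-like, copper-bridged transition state. Cα (R) is controlled by the ligand, which must place hydride on the Si face of the (E)-alkene; C6 and C1′ are carried through, and the new ring centres C2 and C3 may form as a mixture because C2 becomes sp2 and C3 loses its oxygen in step 12. The step needs 1,4- over 1,2-reduction and an enolate that does not equilibrate towards C6: the β,β-disubstituted enone and the hindered, non-conjugated C3 ketone should secure the first, the non-basic medium and fast silyl transfer the second, and because C1′ has no hydrogen the C3 ketone can only be the acceptor. The aqueous acetic acid work-up removes the labile alkoxysilyl and triethylsilyl groups (not the TBDPS ether) to give diol 17.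

Step 11
Reactants: 17
Product: 18 (3R,5S)-5-{[(tert-butyldiphenylsilyl)oxy]methyl}-3-methyl-7a-[(1S)-1,3,3-trimethylcyclohexyl]hexahydro-1-benzofuran-2,4-dione
Conditions: TEMPO (20 mol %), PhI(OAc)2 (2.5 equiv), CH2Cl2, 23 °C
Reagents that add atoms: none
Why: TEMPO/PhI(OAc)2 oxidative lactonisation of a 1,4-diol, in which the primary alcohol is oxidised to the aldehyde, trapped by the tertiary C3 hydroxyl as a lactol and oxidised on to the γ-lactone, all while C2 is still sp3 so that Cα is not prone to enolise.

Step 12
Reactants: 18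
Product: 19 (2R)-2-[(5S)-5-{[(tert-butyldiphenylsilyl)oxy]methyl}-6-oxo-2-[(1S)-1,3,3-trimethylcyclohexyl]cyclohex-1-en-1-yl]propanoic acid
Conditions: DBU (1.5 equiv), CH2Cl2, 0 °C; aq. citric acid
Reagents that add atoms: none
Why: E1cB elimination of a β-acyloxy ketone, in which DBU removes the acidic C2–H and the lactone carboxylate leaves from C3, opening the temporary ring, creating the tetrasubstituted C2=C3 enone and freeing the acid as a carboxylate that shields Cα from deprotonation.

Step 13
Reactants: 19
Product: 20 (2R)-2-[(5S)-5-(hydroxymethyl)-6-oxo-2-[(1S)-1,3,3-trimethylcyclohexyl]cyclohex-1-en-1-yl]propanoic acid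
Conditions: HF·pyridine, THF, 0 → 23 °C
Reagents that add atoms: none
Why: fluoride-mediated desilylation under buffered acidic conditions frees the primary alcohol without base, so retro-aldol loss of formaldehyde and epimerisation at C6 should be avoided.

Step 14
Reactants: 20
Product: 21 (2R)-2-[(5S)-5-[(formyloxy)methyl]-6-oxo-2-[(1S)-1,3,3-trimethylcyclohexyl]cyclohex-1-en-1-yl]propanoic acid
Conditions: HCO2H (98 %, neat), 23 °C; evaporate with toluene
Reagents that add atoms: formic acid, O=CO
Why: acid-catalysed Fischer-type formylation in neat formic acid esterifies the primary alcohol, leaves the carboxylic acid unchanged and is too mild to eliminate the resulting β-acyloxy ketone.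

**Compound list**

1 | 3-methylcyclohex-2-en-1-one | CC1=CC(=O)CCC1 | starting material
2 | hex-1-yne | CCCCC#C | starting material
3 | (E)-hex-1-en-1-yl(diisobutyl)aluminium | CCCC/C=C/[Al](CC(C)C)CC(C)C | intermediate (not isolated)
4 | (3S)-3-[(1E)-hex-1-en-1-yl]-3-methylcyclohexan-1-one | CCCC/C=C/[C@@]1(C)CCCC(=O)C1 | intermediate
5 | (1S)-1-[(1E)-hex-1-en-1-yl]-1,3,3-trimethylcyclohexane | CCCC/C=C/[C@@]1(C)CCCC(C)(C)C1 | intermediate
6 | 3-butyl-5-[(1S)-1,3,3-trimethylcyclohexyl]-1,2,4-trioxolane | CCCCC1OOC(O1)[C@@]2(C)CCCC(C)(C)C2 | intermediate (not isolated)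
7 | (1S)-1,3,3-trimethylcyclohexane-1-carbaldehyde | O=C[C@@]1(C)CCCC(C)(C)C1 | intermediate
8 | 1-[(1S)-1,3,3-trimethylcyclohexyl]prop-2-en-1-ol | C=CC(O)[C@@]1(C)CCCC(C)(C)C1 | intermediate
9 | 1-[(1S)-1,3,3-trimethylcyclohexyl]prop-2-en-1-one | C=CC(=O)[C@@]1(C)CCCC(C)(C)C1 | intermediate
10 | 3-[(tert-butyldiphenylsilyl)oxy]propanal | O=CCCO[Si](c1ccccc1)(c1ccccc1)C(C)(C)C | starting material
11 | (2S)-2-{[(tert-butyldiphenylsilyl)oxy]methyl}-5-oxo-5-[(1S)-1,3,3-trimethylcyclohexyl]pentanal | O=C[C@H](CO[Si](c1ccccc1)(c1ccccc1)C(C)(C)C)CCC(=O)[C@@]2(C)CCCC(C)(C)C2 | intermediate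
12 | (2E)-3-iodo-2-methylprop-2-en-1-ol | I/C=C(\C)CO | starting material
13 | triethyl{[(2E)-3-iodo-2-methylprop-2-en-1-yl]oxy}silane | I/C=C(\C)CO[Si](CC)(CC)CC | intermediate
14 | (4S,6E)-4-{[(tert-butyldiphenylsilyl)oxy]methyl}-5-hydroxy-7-methyl-8-[(triethylsilyl)oxy]-1-[(1S)-1,3,3-trimethylcyclohexyl]oct-6-en-1-one | C/C(=C\C(O)[C@H](CO[Si](c1ccccc1)(c1ccccc1)C(C)(C)C)CCC(=O)[C@@]2(C)CCCC(C)(C)C2)CO[Si](CC)(CC)CC | intermediate
15 | (4S,6E)-4-{[(tert-butyldiphenylsilyl)oxy]methyl}-7-methyl-8-[(triethylsilyl)oxy]-1-[(1S)-1,3,3-trimethylcyclohexyl]oct-6-ene-1,5-dione | C/C(=C\C(=O)[C@H](CO[Si](c1ccccc1)(c1ccccc1)C(C)(C)C)CCC(=O)[C@@]2(C)CCCC(C)(C)C2)CO[Si](CC)(CC)CC | intermediate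
16 | (6S)-6-{[(tert-butyldiphenylsilyl)oxy]methyl}-3-{[diethoxy(methyl)silyl]oxy}-2-[(2R)-1-[(triethylsilyl)oxy]propan-2-yl]-3-[(1S)-1,3,3-trimethylcyclohexyl]cyclohexan-1-one | C[C@@H](CO[Si](CC)(CC)CC)C1C(=O)[C@H](CO[Si](c2ccccc2)(c2ccccc2)C(C)(C)C)CCC1(O[Si](C)(OCC)OCC)[C@@]3(C)CCCC(C)(C)C3 | intermediate (not isolated)
17 | (6S)-6-{[(tert-butyldiphenylsilyl)oxy]methyl}-3-hydroxy-2-[(2R)-1-hydroxypropan-2-yl]-3-[(1S)-1,3,3-trimethylcyclohexyl]cyclohexan-1-one | C[C@@H](CO)C1C(=O)[C@H](CO[Si](c2ccccc2)(c2ccccc2)C(C)(C)C)CCC1(O)[C@@]3(C)CCCC(C)(C)C3 | intermediate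
18 | (3R,5S)-5-{[(tert-butyldiphenylsilyl)oxy]methyl}-3-methyl-7a-[(1S)-1,3,3-trimethylcyclohexyl]hexahydro-1-benzofuran-2,4-dione | C[C@H]1C(=O)OC2(CC[C@@H](CO[Si](c3ccccc3)(c3ccccc3)C(C)(C)C)C(=O)C12)[C@@]4(C)CCCC(C)(C)C4 | intermediate
19 | (2R)-2-[(5S)-5-{[(tert-butyldiphenylsilyl)oxy]methyl}-6-oxo-2-[(1S)-1,3,3-trimethylcyclohexyl]cyclohex-1-en-1-yl]propanoic acid | C[C@@H](C(=O)O)C1=C([C@@]2(C)CCCC(C)(C)C2)CC[C@@H](CO[Si](c3ccccc3)(c3ccccc3)C(C)(C)C)C1=O | intermediate
20 | (2R)-2-[(5S)-5-(hydroxymethyl)-6-oxo-2-[(1S)-1,3,3-trimethylcyclohexyl]cyclohex-1-en-1-yl]propanoic acid | C[C@@H](C(=O)O)C1=C([C@@]2(C)CCCC(C)(C)C2)CC[C@@H](CO)C1=O | intermediate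
21 | (2R)-2-[(5S)-5-[(formyloxy)methyl]-6-oxo-2-[(1S)-1,3,3-trimethylcyclohexyl]cyclohex-1-en-1-yl]propanoic acid | C[C@@H](C(=O)O)C1=C([C@@]2(C)CCCC(C)(C)C2)CC[C@@H](COC=O)C1=O | target

**Step count and risks**

Total steps: 14. Longest linear sequence: 13 (steps 1–6 and 8–14; step 7 is a one-step side branch).

Step 10 (key step). What may go wrong: silyl transfer to the copper enolate may outrun its addition to the hindered C3 carbonyl, so that the chain is reduced but not closed; hydride delivery to Cα may also be less face-selective than on simpler enones. Fallback (ring closure by a Lewis-acid aldol on an isolated, regiodefined enol ether instead of the copper enolate): starting from 15, the same CuH/Josiphos reduction is run with PhMe2SiH, which should stop at the (Z)-dimethylphenylsilyl enol ether F1, with Cα already set and the enol ether fixed at C1=C2. TiCl4 in CH2Cl2 at −78 °C then activates the C3 ketone for an intramolecular Mukaiyama aldol addition, and the AcOH/THF/H2O work-up removes the triethylsilyl group, so the sequence returns to the route at diol 17.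

Step 2. What may go wrong: after the first methyl transfer the tertiary titanium alkoxide may ionise and lose a proton faster than it accepts the second methyl group, giving methylcyclohexenes; the Lewis acid may also isomerise the side-chain alkene. Fallback (buy the gem-dimethyl group instead of making it): alane 3 is added under the conditions of step 1 to isophorone F2 (purchased), using the mirror-image ligand because the CMe2 group now lies on the other arm of the ring; this should give ketone F3. Wolff–Kishner reduction (N2H4·H2O, KOH, diethylene glycol, 200 °C) then removes the carbonyl group and returns to the route at alkene 5. Isophorone is the slower acceptor (axial methyl next to the reacting carbon), which is why this is the fallback and not the main line.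

Step 12. What may go wrong: if the ring-fusion hydrogen at C2 of lactone 18 is poorly accessible, enolisation towards C6 (epimerisation) competes with the E1cB opening. Fallback (base-free dehydration of the tertiary alcohol, oxidation afterwards): starting from diol 17, the primary alcohol is re-silylated (TESCl, imidazole) to give F4, Martin sulfurane (CH2Cl2, 0 °C) dehydrates the tertiary C3 alcohol to enone F5, and AcOH/THF/H2O frees the primary alcohol F6. TEMPO/PhI(OAc)2 in MeCN–pH 7 buffer followed by NaClO2 in the same flask oxidises F6 to acid 19, where the route is rejoined. The price is a transient α-alkenyl aldehyde whose Cα could enolise, hence the buffered, fast oxidation.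

Further compounds
F1 | step 10 | (2R,3Z,5S)-5-{[(tert-butyldiphenylsilyl)oxy]methyl}-4-{[dimethyl(phenyl)silyl]oxy}-2-methyl-1-[(triethylsilyl)oxy]-8-[(1S)-1,3,3-trimethylcyclohexyl]oct-3-en-8-one | C[C@@H](CO[Si](CC)(CC)CC)/C=C(\O[Si](C)(C)c1ccccc1)[C@H](CO[Si](c2ccccc2)(c2ccccc2)C(C)(C)C)CCC(=O)[C@@]3(C)CCCC(C)(C)C3
F2 | step 2 | isophorone (3,5,5-trimethylcyclohex-2-en-1-one, purchased) | CC1=CC(=O)CC(C)(C)C1
F3 | step 2 | (3R)-3-[(1E)-hex-1-en-1-yl]-3,5,5-trimethylcyclohexan-1-one | CCCC/C=C/[C@@]1(C)CC(=O)CC(C)(C)C1
F4 | step 12 | (6S)-6-{[(tert-butyldiphenylsilyl)oxy]methyl}-3-hydroxy-2-[(2R)-1-[(triethylsilyl)oxy]propan-2-yl]-3-[(1S)-1,3,3-trimethylcyclohexyl]cyclohexan-1-one | C[C@@H](CO[Si](CC)(CC)CC)C1C(=O)[C@H](CO[Si](c2ccccc2)(c2ccccc2)C(C)(C)C)CCC1(O)[C@@]3(C)CCCC(C)(C)C3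
F5 | step 12 | (6S)-6-{[(tert-butyldiphenylsilyl)oxy]methyl}-2-[(2R)-1-[(triethylsilyl)oxy]propan-2-yl]-3-[(1S)-1,3,3-trimethylcyclohexyl]cyclohex-2-en-1-one | C[C@@H](CO[Si](CC)(CC)CC)C1=C([C@@]2(C)CCCC(C)(C)C2)CC[C@@H](CO[Si](c3ccccc3)(c3ccccc3)C(C)(C)C)C1=O
F6 | step 12 | (6S)-6-{[(tert-butyldiphenylsilyl)oxy]methyl}-2-[(2R)-1-hydroxypropan-2-yl]-3-[(1S)-1,3,3-trimethylcyclohexyl]cyclohex-2-en-1-one | C[C@@H](CO)C1=C([C@@]2(C)CCCC(C)(C)C2)CC[C@@H](CO[Si](c3ccccc3)(c3ccccc3)C(C)(C)C)C1=O
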